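The whole plan rests on one observation: C3 of pyranone ring C is a lone CH lodged between C2, which carries the tridecyl chain, and the C4 carbonyl. Deleting that carbon leaves a 2-tridecylbenzofuran-3(2H)-one, which is easy to assemble from commercial 4,6-dimethoxybenzofuran-3(2H)-one and tridecanal. In the forward direction the missing carbon is delivered as dibromocarbene to the furan C2=C3 bond of the 3-silyloxybenzofuran 6; the cyclopropane adduct opens and sheds its silyl group, so that the C2–C3 and C3–C4 bonds and the six-membered ring C arise in a single operation as 3-bromochromone 10. Reductive removal of bromine and cleavage of the two methyl ethers complete the synthesis.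

Key step: step 4

Remark on the chemistry: ketone 5 is carried as the racemate; its single stereocentre at C2 is erased on enol silylation and the target has none.

Step 1
Reactants: 1 4,6-dimethoxybenzofuran-3(2H)-one; 2 tridecanal
Product: 4 (Z)-4,6-dimethoxy-2-tridecylidenebenzofuran-3(2H)-one, via aldol adduct 3 (not isolated)
Conditions: neutral Al2O3, CH2Cl2, rt, 2 added slowly
Reagents that add atoms: none
Why: Aldol condensation of the aurone type: the C2 methylene of 1 is unusually acidic because its enol is an aromatic 3-hydroxybenzofuran, the alumina surface brings this enol onto the aldehyde and dehydrates aldol 3 to the conjugated alkylidene, whose Z isomer (chain syn to the ring oxygen) is the thermodynamic one; the two stereocentres of 3 vanish on dehydration.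

Step 2
Reactants: 4 (Z)-4,6-dimethoxy-2-tridecylidenebenzofuran-3(2H)-one
Product: 5 4,6-dimethoxy-2-tridecylbenzofuran-3(2H)-one (racemic)
Conditions: H2 (1 atm), 10% Pd/C, EtOAc, rt
Reagents that add atoms: none
Why: Heterogeneous catalytic hydrogenation should saturate the trisubstituted, conjugated exocyclic alkene far faster than it touches the electron-rich aryl ketone (a vinylogous ester flanked by donor oxygens) or the aryl ethers; the new C2 stereocentre forms without control as the racemate, which is immaterial because step 3 makes C2 planar again.

Step 3
Reactants: 5 4,6-dimethoxy-2-tridecylbenzofuran-3(2H)-one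
Product: 6 tert-butyl[(4,6-dimethoxy-2-tridecylbenzofuran-3-yl)oxy]dimethylsilane
Conditions: TBSOTf, Et3N, CH2Cl2, 0 °C, Ar
Reagents that add atoms: tert-butyldimethylsilyl trifluoromethanesulfonate (TBSOTf), CC(C)(C)[Si](C)(C)OS(=O)(=O)C(F)(F)F
Why: Silyl enol ether formation by soft enolisation: the silyl triflate activates the carbonyl oxygen, triethylamine removes the acidic C2–H, and O-silylation is strongly favoured because it turns the dihydrofuranone into an aromatic benzofuran; TBS is chosen over smaller silyl groups so that the Si–O bond withstands tert-butoxide in step 4, and the crude ketone is silylated under argon to forestall autoxidation at C2.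

Step 4
Reactants: 6 tert-butyl[(4,6-dimethoxy-2-tridecylbenzofuran-3-yl)oxy]dimethylsilane; 7 bromoform
Product: 10 3-bromo-5,7-dimethoxy-2-tridecyl-4H-chromen-4-one, via dibromocyclopropane adduct 8 (not isolated), via 4-silyloxybenzopyrylium bromide 9 (not isolated)
Conditions: KOtBu (2.5 equiv), hexane, −20 °C; 7 (1.5 equiv) added dropwise; → rt
Reagents that add atoms: none
Why: KOtBu deprotonates bromoform and the tribromomethyl anion loses bromide to give singlet dibromocarbene, which adds in a concerted [2+1] manner to the furan C2=C3 bond of 6, the most electron-rich π bond present because it carries both the ring oxygen and the silyloxy group, so the dimethoxybenzene ring is left alone. Adduct 8 ionises one C–Br bond while the shared C–C bond opens in a disrotatory two-electron electrocyclic process, pushed by the lone pairs of O1 and of the silyloxy oxygen, to give the aromatic benzopyrylium bromide 9; ring C is therefore closed by ring enlargement of the [2+1] adduct and not by a cyclisation, the carbene carbon becoming C3 bonded to the old furan C2 (new C2) and the old ketone carbon (new C4). Removal of the silyl group from 9 by bromide or tert-butoxide unveils the C4 carbonyl, the silicon ending as tert-butoxy(tert-butyl)dimethylsilane. The closest known reaction types are the dihalocarbene one-carbon ring expansion of cyclic silyl enol ethers to α-halo enones and the Ciamician–Dennstedt ring enlargement of indoles and benzofurans. No stereocentre is formed; the step needs chemoselectivity for the enol ether double bond and survival of the Si–O bond until the carbene has added, which the bulky TBS group, the sparingly soluble base in hexane and the low temperature should secure.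

Step 5
Reactants: 10 3-bromo-5,7-dimethoxy-2-tridecyl-4H-chromen-4-one
Product: 11 5,7-dimethoxy-2-tridecyl-4H-chromen-4-one
Conditions: Pd(OAc)2 (5 mol %), PPh3 (15 mol %), HCO2Na, DMF, 80 °C
Reagents that add atoms: none
Why: Palladium-catalysed formate hydrodehalogenation: zerovalent palladium generated from Pd(OAc)2 and PPh3 inserts into the activated C3–Br bond of the α-bromo enone, formate displaces bromide and loses CO2 to give a palladium hydride, and reductive elimination forms C3–H without affecting the C2=C3 bond, the carbonyl or the ethers.

Step 6
Reactants: 11 5,7-dimethoxy-2-tridecyl-4H-chromen-4-one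
Product: 13 5,7-dihydroxy-2-tridecyl-4H-chromen-4-one, via bis(dibromoboryl) ether 12 (not isolated)
Conditions: BBr3 (6 equiv), CH2Cl2, −78 °C → rt; then H2O, 0 °C
Reagents that add atoms: none
Why: Lewis-acid ether cleavage: BBr3 coordinates each methoxy oxygen and bromide attacks the methyl group in an SN2 step, the 5-methoxy group reacting first because boron chelates between O5 and the C4 carbonyl while the 7-methoxy group needs the excess of reagent and room temperature, and aqueous work-up hydrolyses borate 12 to the free diol.

Compound list
1 | 4,6-dimethoxybenzofuran-3(2H)-one | COc1cc(OC)c2c(c1)OCC2=O | starting material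
2 | tridecanal | CCCCCCCCCCCCC=O | starting material
3 | 2-(1-hydroxytridecyl)-4,6-dimethoxybenzofuran-3(2H)-one (aldol adduct, mixture of racemic diastereomers, not isolated) | CCCCCCCCCCCCC(O)C1Oc2cc(OC)cc(OC)c2C1=O | intermediate
4 | (Z)-4,6-dimethoxy-2-tridecylidenebenzofuran-3(2H)-one | CCCCCCCCCCCC/C=C1\Oc2cc(OC)cc(OC)c2C1=O | intermediate
5 | 4,6-dimethoxy-2-tridecylbenzofuran-3(2H)-one (racemic) | CCCCCCCCCCCCCC1Oc2cc(OC)cc(OC)c2C1=O | intermediate
6 | tert-butyl[(4,6-dimethoxy-2-tridecylbenzofuran-3-yl)oxy]dimethylsilane | CCCCCCCCCCCCCc1oc2cc(OC)cc(OC)c2c1O[Si](C)(C)C(C)(C)C | intermediate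
7 | bromoform | BrC(Br)Br | starting material
8 | 1,1-dibromo-6b-[(tert-butyldimethylsilyl)oxy]-4,6-dimethoxy-1a-tridecyl-1a,6b-dihydro-1H-cyclopropa[b]benzofuran (racemic, cis-fused, not isolated) | CCCCCCCCCCCCCC12Oc3cc(OC)cc(OC)c3C1(O[Si](C)(C)C(C)(C)C)C2(Br)Br | intermediate
9 | 3-bromo-4-[(tert-butyldimethylsilyl)oxy]-5,7-dimethoxy-2-tridecylchromenylium bromide (not isolated) | CCCCCCCCCCCCCc1[o+]c2cc(OC)cc(OC)c2c(O[Si](C)(C)C(C)(C)C)c1Br.[Br-] | intermediate
10 | 3-bromo-5,7-dimethoxy-2-tridecyl-4H-chromen-4-one | CCCCCCCCCCCCCc1oc2cc(OC)cc(OC)c2c(=O)c1Br | intermediate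
11 | 5,7-dimethoxy-2-tridecyl-4H-chromen-4-one | CCCCCCCCCCCCCc1cc(=O)c2c(OC)cc(OC)cc2o1 | intermediate
12 | 5,7-bis[(dibromoboryl)oxy]-2-tridecyl-4H-chromen-4-one (not isolated) | CCCCCCCCCCCCCc1cc(=O)c2c(OB(Br)Br)cc(OB(Br)Br)cc2o1 | intermediate
13 | 5,7-dihydroxy-2-tridecyl-4H-chromen-4-one | CCCCCCCCCCCCCc1cc(=O)c2c(O)cc(O)cc2o1 | target

Total step count: 6
Longest linear sequence: 6 steps (from 1 to 13)

Steps most likely to fail

Step 4. Tert-butoxide may attack silicon before the carbene has added, returning the enolate of 5, and the base may open ring C of the bromochromone as it forms. The fallback keeps the one-carbon insertion but avoids base and bromine. It sets out from 6: cyclopropanation with the Furukawa zinc carbenoid (Et2Zn, CH2I2, CH2Cl2, 0 °C → rt; Simmons–Smith reaction) should give 6b-[(tert-butyldimethylsilyl)oxy]-4,6-dimethoxy-1a-tridecyl-1a,6b-dihydro-1H-cyclopropa[b]benzofuran F1. FeCl3 in DMF at 0 °C (Ito–Saegusa oxidative ring enlargement of siloxycyclopropanes) should then cleave the shared C–C bond through an alkoxy radical, the silyl group leaving as the chlorosilane and being collected as the silanol after work-up. The resulting oxygen-stabilised C2 radical takes up chlorine to give 2-chloro-5,7-dimethoxy-2-tridecylchroman-4-one F2, which loses HCl on treatment with NaOAc in MeOH. The route is rejoined at 11, so step 5 is no longer needed.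

Step 1. The enolisable aldehyde may condense with itself, and a second molecule of 1 may add in conjugate fashion to the freshly formed alkylidene. The fallback separates enol formation from C–C bond formation and sets out from 1 and 2. Silylation of 1 (TBSOTf, Et3N, CH2Cl2, 0 °C) should give tert-butyl[(4,6-dimethoxybenzofuran-3-yl)oxy]dimethylsilane F3. A Mukaiyama aldol addition of F3 to 2 (BF3·OEt2, CH2Cl2, −78 °C) then stops cleanly at aldol 3, which is isolated in this variant, the silyl group leaving as the fluorosilane. Acid-catalysed dehydration (TsOH cat., toluene, 60 °C) brings the route back at 4.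

Step 3. Ketone 5 may autoxidise at its tertiary C2–H under the basic silylation conditions or on handling, and the electron-rich silyl enol ether may hydrolyse on silica. The fallback bypasses the ketone and sets out from 4, whose enone is locked s-cis. A 1,4-hydrosilylation with tBuMe2SiH and Karstedt's catalyst Pt2[(CH2=CHSiMe2)2O]3 (zerovalent platinum) in toluene at 60 °C should deliver hydride to the exocyclic carbon and silicon to oxygen. The route is rejoined directly at 6, which replaces steps 2 and 3 by one operation.

Further compounds
F1 | step 4 | 6b-[(tert-butyldimethylsilyl)oxy]-4,6-dimethoxy-1a-tridecyl-1a,6b-dihydro-1H-cyclopropa[b]benzofuran (racemic, cis-fused) | CCCCCCCCCCCCCC12CC1(O[Si](C)(C)C(C)(C)C)c1c(OC)cc(OC)cc1O2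
F2 | step 4 | 2-chloro-5,7-dimethoxy-2-tridecylchroman-4-one (racemic) | CCCCCCCCCCCCCC1(Cl)CC(=O)c2c(OC)cc(OC)cc2O1
F3 | step 1 | tert-butyl[(4,6-dimethoxybenzofuran-3-yl)oxy]dimethylsilane | COc1cc(OC)c2c(c1)occ2O[Si](C)(C)C(C)(C)C
F0 | step 3 | none | none
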